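**Retrosynthetic overview**
1. Feature: ring A (C5a, C6, C7, C8, C9, C9a) is a masked quinone. The C7 hydroxyl lies para to the lactone oxygen on C9a, and the pyran oxygen O1' sits on C8. At the quinone level C8 is the only C-H carbon, it is β to the C9a carbonyl, and a hydroxyl at the end of a (Z)-C4'=C3'-C2'Me2 chain on C9 can reach it.
2. Late disconnections: the two ring B MOM ethers; then the lactone bond O10-C11 (seven-membered ring, closed last from a pentafluorophenyl ester, because acyl transfer from a methyl ester to an aryl oxygen is uphill); then the pyran bond C8-O1' (key step).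
3. The aryloxyquinone comes from its C7/C9a dimethyl ether with (NH4)2Ce(NO3)6. The Z chain comes from Sonogashira coupling at C9-Br and semihydrogenation. The ester comes from the aldehyde that first activates ring B for SNAr formation of O5.
4. Ring A fragment: electrophilic bromination of a 1,2,4-trioxygenated ring goes to C8 (para to the C5a oxygen) and would attack a prenyl group. C9-Br and C5a-OH are therefore both taken from the two equivalent bromines of 2,6-dibromo-4-methoxyphenol, and the C6 prenyl group is delivered from O5a by Claisen rearrangement.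
5. Ring B fragment: 1-fluoro-3,5-dimethoxybenzene by formylation, bromination, methyl-to-MOM exchange and Stille prenylation. Ring order: A and B purchased, then the pyran ring, then the lactone ring.

Key step: step 18

Remark: depsidone numbering is used throughout (ring B C1-C4a and C11a, ether O5, ring A C5a-C9a, lactone O10-C11, pyran O1'-C4'). Tributyl(3-methylbut-2-enyl)stannane is assumed to be a purchasable reagent.

**Step 1**
Reactants: 1 4-methoxyphenol
Product: 2 2,6-dibromo-4-methoxyphenol
Conditions: Br2 (2.1 equiv), CH2Cl2, 0 °C to rt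
Reagents that add atoms: bromine, BrBr
Why: Electrophilic aromatic bromination, in which the free hydroxyl is the stronger director and its para position is blocked, so both bromines should enter ortho to it and give a symmetric product.

**Step 2**
Reactants: 2 2,6-dibromo-4-methoxyphenol
Product: 3 1,3-dibromo-2,5-dimethoxybenzene
Conditions: MeI, K2CO3, DMF, rt
Reagents that add atoms: iodomethane, CI
Why: Williamson O-methylation of an acidic dibromophenol, which turns the future C7/C9a oxygens into a hydroquinone dimethyl ether that tolerates every later step up to the oxidation.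

**Step 3**
Reactants: 3 1,3-dibromo-2,5-dimethoxybenzene
Product: 6 3-bromo-2,5-dimethoxyphenol, via aryllithium 4 (not isolated), via arylboronate 5 (not isolated)
Conditions: n-BuLi (1.0 equiv), THF, -78 °C; B(OMe)3, -78 °C to rt; then AcOH, 30% H2O2, 0 °C to rt
Reagents that add atoms: hydrogen peroxide, OO; n-butyllithium, [Li]CCCC (lithium kept only in 4); trimethyl borate, COB(OC)OC (atoms kept only in 5)
Why: Bromine-lithium exchange, borylation and oxidative hydroxydeboronation; because the two bromines are equivalent, one exchange fixes the adjacent order C5a-OH, C9a-OMe, C9-Br without any regiochemical choice.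

**Step 4**
Reactants: 7 2-methylbut-3-en-2-ol
Product: 8 tert-butyl 2-methylbut-3-en-2-yl carbonate
Conditions: n-BuLi, THF, 0 °C; Boc2O, 0 °C to rt
Reagents that add atoms: di-tert-butyl dicarbonate, CC(C)(C)OC(=O)OC(=O)OC(C)(C)C
Why: Acylation of the lithium alkoxide of a tertiary allylic alcohol by the dicarbonate, a standard way to make mixed allylic carbonates.

**Step 5**
Reactants: 6 3-bromo-2,5-dimethoxyphenol; 8 tert-butyl 2-methylbut-3-en-2-yl carbonate
Product: 9 1-bromo-2,5-dimethoxy-3-[(2-methylbut-3-en-2-yl)oxy]benzene
Conditions: Pd(PPh3)4 (3 mol %), THF, 0 °C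
Reagents that add atoms: none
Why: Tsuji-Trost O-allylation, in which ionization and decarboxylation give a 1,1-dimethylallylpalladium species and tert-butoxide, the phenoxide attacks the more substituted terminus under kinetic control, and the electron-rich C-Br bond should not undergo oxidative addition at 0 °C.

**Step 6**
Reactants: 9 1-bromo-2,5-dimethoxy-3-[(2-methylbut-3-en-2-yl)oxy]benzene
Product: 11 3-bromo-2,5-dimethoxy-6-(3-methylbut-2-enyl)phenol, via dienone 10 (not isolated)
Conditions: PhNEt2, 130 °C
Reagents that add atoms: none
Why: Aromatic Claisen rearrangement, in which the [3,3] shift from O5a can end productively only at C6 (the other ortho carbon, C9a, bears methoxy and cannot rearomatize), allyl inversion turns the 1,1-dimethylallyl group into prenyl, and the basic solvent holds back chroman formation.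

**Step 7**
Reactants: 12 1-fluoro-3,5-dimethoxybenzene
Product: 14 2-fluoro-4,6-dimethoxybenzaldehyde, via iminium chloride 13 (not isolated)
Conditions: POCl3, DMF, 0 to 70 °C; then ice-water
Reagents that add atoms: N,N-dimethylformamide, CN(C)C=O; water, O; phosphoryl chloride, O=P(Cl)(Cl)Cl (chloride ion of 13 only)
Why: Vilsmeier-Haack formylation, which should prefer the carbon para to one methoxy group and next to the small fluorine over the crowded carbon between the two methoxy groups.

**Step 8**
Reactants: 14 2-fluoro-4,6-dimethoxybenzaldehyde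
Product: 15 3-bromo-2-fluoro-4,6-dimethoxybenzaldehyde
Conditions: NBS, MeCN, 0 °C to rt
Reagents that add atoms: N-bromosuccinimide, O=C1CCC(=O)N1Br
Why: Electrophilic aromatic bromination at the carbon ortho to one methoxy group and para to the other (future C4), since attack between the two methoxy groups would twist both out of conjugation.

**Step 9**
Reactants: 15 3-bromo-2-fluoro-4,6-dimethoxybenzaldehyde
Product: 16 3-bromo-2-fluoro-4,6-dihydroxybenzaldehyde
Conditions: BBr3 (4 equiv), CH2Cl2, -78 °C to rt; then H2O
Reagents that add atoms: none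
Why: Lewis-acid cleavage of aryl methyl ethers, carried out before any prenyl group is present because the methyl ethers could not be removed at the end.

**Step 10**
Reactants: 16 3-bromo-2-fluoro-4,6-dihydroxybenzaldehyde
Product: 17 3-bromo-2-fluoro-4,6-bis(methoxymethoxy)benzaldehyde
Conditions: NaH, MOMCl, DMF, 0 °C to rt
Reagents that add atoms: chloromethyl methyl ether, COCCl
Why: O-alkylation of the bis-phenoxide, with full deprotonation by NaH so that the hydrogen-bonded hydroxyl next to the aldehyde also reacts.

**Step 11**
Reactants: 17 3-bromo-2-fluoro-4,6-bis(methoxymethoxy)benzaldehyde; 18 tributyl(3-methylbut-2-enyl)stannane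
Product: 19 2-fluoro-4,6-bis(methoxymethoxy)-3-(3-methylbut-2-enyl)benzaldehyde
Conditions: Pd(PPh3)4 (5 mol %), DMF, 100 °C
Reagents that add atoms: none
Why: Stille coupling of an aryl bromide with the prenylstannane, a neutral method that tolerates the aldehyde and the C-F bond and normally gives the linear prenyl arene.

**Step 12**
Reactants: 11 3-bromo-2,5-dimethoxy-6-(3-methylbut-2-enyl)phenol; 19 2-fluoro-4,6-bis(methoxymethoxy)-3-(3-methylbut-2-enyl)benzaldehyde
Product: 20 2-[3-bromo-2,5-dimethoxy-6-(3-methylbut-2-enyl)phenoxy]-4,6-bis(methoxymethoxy)-3-(3-methylbut-2-enyl)benzaldehyde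
Conditions: Cs2CO3, DMF, 110 °C
Reagents that add atoms: none
Why: SNAr etherification, in which the caesium phenoxide of C5a-OH adds to C4a, the ortho aldehyde carries the charge of the Meisenheimer adduct, the two MOM-oxy groups stand meta to the attacked carbon, and fluoride leaves.

**Step 13**
Reactants: 20 bromo diaryl ether aldehyde; 21 2-methylbut-3-yn-2-ol
Product: 22 2-[3-(3-hydroxy-3-methylbut-1-ynyl)-2,5-dimethoxy-6-(3-methylbut-2-enyl)phenoxy]-4,6-bis(methoxymethoxy)-3-(3-methylbut-2-enyl)benzaldehyde
Conditions: PdCl2(MeCN)2 (2 mol %), XPhos (6 mol %), Cs2CO3, MeCN, 75 °C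
Reagents that add atoms: none
Why: Copper-free Sonogashira coupling with a bulky electron-rich phosphine suited to a deactivated aryl bromide; copper and secondary amines are left out so that the aldehyde cannot enter an aldehyde-alkyne-amine coupling.

**Step 14**
Reactants: 22 alkynyl aldehyde
Product: 23 2-[3-(3-hydroxy-3-methylbut-1-ynyl)-2,5-dimethoxy-6-(3-methylbut-2-enyl)phenoxy]-4,6-bis(methoxymethoxy)-3-(3-methylbut-2-enyl)benzoic acid
Conditions: NaClO2, NaH2PO4, 2-methylbut-2-ene (large excess), t-BuOH/THF/H2O, 0 °C to rt
Reagents that add atoms: sodium chlorite, [Na+].[O-]Cl=O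
Why: Pinnick oxidation, placed at the alkyne stage where the side chain is inert, with the excess alkene taking up hypochlorous acid before it can reach the prenyl groups or ring A.

**Step 15**
Reactants: 23 alkynyl benzoic acid
Product: 24 pentafluorophenyl ester of 23
Conditions: C6F5OH, DCC, DMAP (10 mol %), CH2Cl2, 0 °C to rt
Reagents that add atoms: pentafluorophenol, Oc1c(F)c(F)c(F)c(F)c1F
Why: Steglich-type carbodiimide esterification, the usual route to aryl esters of di-ortho-oxygenated benzoic acids, with the tertiary propargylic hydroxyl too hindered to compete.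

**Step 16**
Reactants: 24 alkynyl pentafluorophenyl ester
Product: 25 pentafluorophenyl 2-{3-[(Z)-3-hydroxy-3-methylbut-1-enyl]-2,5-dimethoxy-6-(3-methylbut-2-enyl)phenoxy}-4,6-bis(methoxymethoxy)-3-(3-methylbut-2-enyl)benzoate
Conditions: H2 (1 atm), Pd/CaCO3-Pb(OAc)2, quinoline, EtOAc, rt, stopped after one equivalent of H2
Reagents that add atoms: none
Why: Lindlar-type semihydrogenation, in which syn delivery of hydrogen on the poisoned palladium surface sets the Z geometry of C3'=C4' while the trisubstituted prenyl alkenes and the ester stay untouched.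

**Step 17**
Reactants: 25 Z-alkenyl dimethyl ether
Product: 26 aryloxy-1,4-benzoquinone (C7 and C9a carbonyls, C5a-O-ring B, C6 prenyl, C8-H, C9 (Z)-3-hydroxy-3-methylbut-1-enyl; ring B with C1 and C3 MOM ethers, C4 prenyl and C11 pentafluorophenyl ester)
Conditions: (NH4)2Ce(NO3)6 (2.2 equiv), MeCN/H2O, 0 °C, 10 min
Reagents that add atoms: water, O
Why: Oxidative demethylation of a hydroquinone dimethyl ether by tetravalent cerium, which should strike ring A as the far more electron-rich arene (ring B is deactivated by its ester), with water attacking the two methoxy-bearing carbons; the short cold contact and the near-stoichiometric charge are chosen to spare the MOM ethers, the allylic alcohol and the alkenes.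

**Step 18**
Reactants: 26 aryloxyquinone with (Z)-hydroxyalkenyl chain on C9
Product: 28 chromene hydroquinone (2,2-dimethyl-2H-pyran fused at C8/C9, free C7-OH and C9a-OH, C6 prenyl, ring B pentafluorophenyl ester attached through O5), via dienone adduct 27 (not isolated)
Conditions: (+)-camphor-10-sulfonic acid (5 mol %), CH2Cl2 (0.005 M), 0 °C to rt, argon, dark
Reagents that add atoms: none
Why: The sulfonic acid activates the C9a carbonyl and so raises the electrophilicity of C8; the tertiary hydroxyl, held over that carbon by the Z C3'=C4' bond, adds to it to form C8-O1' and the enol 27, and loss of the C8 proton with enolization of the C7 carbonyl gives the aromatic C7/C9a hydroquinone, so the step is an isomerization that needs no oxidant or reductant. The closest known reaction type is the oxa-Michael addition of alcohols to 1,4-benzoquinones followed by tautomerization to alkoxyhydroquinones, known in intermolecular and intramolecular form. The pyran ring (O1', C2', C3', C4', C9, C8) closes in the 6-endo-trig mode, with the attacked C8=C9 bond inside the new ring, helped by the geminal methyl groups and the few free rotors of the Z chain. No stereocenter survives, because C8 is tetrahedral only in 27 and becomes planar on aromatization. Site selectivity is secured because C8 is the only quinone carbon that bears hydrogen, C5a and C6 are fully substituted and out of reach of the chain, and 1,2-addition to the C9a carbonyl is reversible and cannot aromatize. Acid rather than base is used to avoid tautomerization of the C6 prenylquinone to a quinone methide that would close on O7, and high dilution, argon and darkness hold back hydrogen transfer from 28 to unreacted 26 and Z-to-E isomerization.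

**Step 19**
Reactants: 28 chromene hydroquinone
Product: 29 1,3-di-O-methoxymethyl ether of the target depsidone
Conditions: i-Pr2NEt (2 equiv), degassed CH2Cl2 (0.01 M), rt, argon
Reagents that add atoms: none
Why: Intramolecular transesterification (7-exo-trig lactonization), in which the C9a hydroxyl freed in step 18 is the only one within reach of C11 and the loss of the weakly basic pentafluorophenoxide makes the acyl transfer to an aryl oxygen downhill and much faster than ipso attack at C4a.

**Step 20**
Reactants: 29 di-O-MOM depsidone
Product: 30 target depsidone CNP0263700.0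
Conditions: 3 M aq HCl, THF/i-PrOH, 40 °C
Reagents that add atoms: none
Why: Acid hydrolysis of aryl MOM acetals under the mild aqueous conditions customary for prenylated phenols, without methanol as solvent so that the aryl lactone is not opened and below the acidity at which ortho-prenylphenols close to chromans.

**Compound list**
1 | 4-methoxyphenol | COc1ccc(O)cc1 | starting material
2 | 2,6-dibromo-4-methoxyphenol | COc1cc(Br)c(O)c(Br)c1 | intermediate
3 | 1,3-dibromo-2,5-dimethoxybenzene | COc1cc(Br)c(OC)c(Br)c1 | intermediate
4 | (3-bromo-2,5-dimethoxyphenyl)lithium | [Li]c1cc(OC)cc(Br)c1OC | intermediate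
5 | dimethyl (3-bromo-2,5-dimethoxyphenyl)boronate | COB(OC)c1cc(OC)cc(Br)c1OC | intermediate
6 | 3-bromo-2,5-dimethoxyphenol | COc1cc(O)c(OC)c(Br)c1 | intermediate
7 | 2-methylbut-3-en-2-ol | C=CC(C)(C)O | starting material
8 | tert-butyl 2-methylbut-3-en-2-yl carbonate | C=CC(C)(C)OC(=O)OC(C)(C)C | intermediate
9 | 1-bromo-2,5-dimethoxy-3-[(2-methylbut-3-en-2-yl)oxy]benzene | C=CC(C)(C)Oc1cc(OC)cc(Br)c1OC | intermediate
10 | 3-bromo-2,5-dimethoxy-6-(3-methylbut-2-enyl)cyclohexa-2,4-dien-1-one (racemic, transient) | O=C1C(CC=C(C)C)C(OC)=CC(Br)=C1OC | intermediate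
11 | 3-bromo-2,5-dimethoxy-6-(3-methylbut-2-enyl)phenol | CC(C)=CCc1c(O)c(OC)c(Br)cc1OC | intermediate
12 | 1-fluoro-3,5-dimethoxybenzene | COc1cc(F)cc(OC)c1 | starting material
13 | N-[(2-fluoro-4,6-dimethoxyphenyl)methylidene]-N-methylmethanaminium chloride | C[N+](C)=Cc1c(F)cc(OC)cc1OC.[Cl-] | intermediate
14 | 2-fluoro-4,6-dimethoxybenzaldehyde | COc1cc(F)c(C=O)c(OC)c1 | intermediate
15 | 3-bromo-2-fluoro-4,6-dimethoxybenzaldehyde | COc1cc(OC)c(C=O)c(F)c1Br | intermediate
16 | 3-bromo-2-fluoro-4,6-dihydroxybenzaldehyde | Oc1cc(O)c(C=O)c(F)c1Br | intermediate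
17 | 3-bromo-2-fluoro-4,6-bis(methoxymethoxy)benzaldehyde | COCOc1cc(OCOC)c(C=O)c(F)c1Br | intermediate
18 | tributyl(3-methylbut-2-enyl)stannane | CCCC[Sn](CCCC)(CCCC)CC=C(C)C | starting material
19 | 2-fluoro-4,6-bis(methoxymethoxy)-3-(3-methylbut-2-enyl)benzaldehyde | COCOc1cc(OCOC)c(C=O)c(F)c1CC=C(C)C | intermediate
20 | bromo diaryl ether aldehyde | CC(C)=CCc1c(OC)cc(Br)c(OC)c1Oc1c(CC=C(C)C)c(OCOC)cc(OCOC)c1C=O | intermediate
21 | 2-methylbut-3-yn-2-ol | CC(C)(O)C#C | starting material
22 | alkynyl diaryl ether aldehyde | CC(C)=CCc1c(OC)cc(C#CC(C)(C)O)c(OC)c1Oc1c(CC=C(C)C)c(OCOC)cc(OCOC)c1C=O | intermediate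
23 | alkynyl diaryl ether benzoic acid | CC(C)=CCc1c(OC)cc(C#CC(C)(C)O)c(OC)c1Oc1c(CC=C(C)C)c(OCOC)cc(OCOC)c1C(=O)O | intermediate
24 | alkynyl pentafluorophenyl ester | CC(C)=CCc1c(OC)cc(C#CC(C)(C)O)c(OC)c1Oc1c(CC=C(C)C)c(OCOC)cc(OCOC)c1C(=O)Oc1c(F)c(F)c(F)c(F)c1F | intermediate
25 | (Z)-alkenyl pentafluorophenyl ester | CC(C)=CCc1c(OC)cc(/C=C\C(C)(C)O)c(OC)c1Oc1c(CC=C(C)C)c(OCOC)cc(OCOC)c1C(=O)Oc1c(F)c(F)c(F)c(F)c1F | intermediate
26 | aryloxyquinone with (Z)-hydroxyalkenyl chain on C9 (key-step precursor) | CC(C)=CCC1=C(Oc2c(CC=C(C)C)c(OCOC)cc(OCOC)c2C(=O)Oc2c(F)c(F)c(F)c(F)c2F)C(=O)C(/C=C\C(C)(C)O)=CC1=O | intermediate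
27 | C8-alkoxy enol-dienone adduct (racemic at C8, transient) | CC(C)=CCC1=C(Oc3c(CC=C(C)C)c(OCOC)cc(OCOC)c3C(=O)Oc3c(F)c(F)c(F)c(F)c3F)C(O)=C2C=CC(C)(C)OC2C1=O | intermediate
28 | chromene hydroquinone (key-step product) | CC(C)=CCc1c(O)c2OC(C)(C)C=Cc2c(O)c1Oc1c(CC=C(C)C)c(OCOC)cc(OCOC)c1C(=O)Oc1c(F)c(F)c(F)c(F)c1F | intermediate
29 | 1,3-di-O-MOM depsidone | CC(C)=CCc1c(O)c2c(c3c1Oc1c(CC=C(C)C)c(OCOC)cc(OCOC)c1C(=O)O3)C=CC(C)(C)O2 | intermediate
30 | CNP0263700.0 | CC(C)=CCc1c(O)c2c(c3c1Oc1c(CC=C(C)C)c(O)cc(O)c1C(=O)O3)C=CC(C)(C)O2 | target

**Totals**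
Total step count: 20.
Longest linear sequence: 14 steps (1, 2, 3, 5, 6, then 12-20). The ring B branch (7-11, then 12-20) is equally long.

**Steps most likely to fail**

Step 18 (key step).
- What may go wrong: hydrogen transfer from the electron-rich hydroquinone, as it forms, to quinone that has not yet cyclized. This would divert material into an uncyclized hydroquinone whose chain can dehydrate onto O9a. Slow tautomerization of the C6 prenylquinone toward closure on O7 is a second drain.
- Fallback: it sets out from 26 and gives up redox neutrality. The closure is run in the presence of excess Ag2O and MgSO4 in CH2Cl2 in the dark, so that all material stays at the quinone level until it has cyclized. Every hydroquinone that forms is oxidized at once to the chromenequinone F1. Reduction of F1 with aqueous Na2S2O4 in EtOAc then rejoins the route at 28.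

Step 12.
- What may go wrong: very slow addition of a doubly ortho-substituted phenoxide to a C-F carbon that is flanked by the aldehyde and an allylic CH2. That carbon is only moderately activated, because two alkoxy groups feed electron density into the aldehyde. Thermal degradation of the aldehyde would then compete at the temperature needed.
- Fallback: it sets out from 11 and 17 and changes the order of bond formation.
  - Copper-free Sonogashira coupling of 11 with 21 gives the alkynylphenol F2.
  - SNAr of F2 on the bromofluoroaldehyde 17, whose C4 bromine withdraws charge from the attacked carbon where the prenyl CH2 donated, gives the bromo diaryl ether F3.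
  - Stille coupling of the single remaining bromide of F3 with 18 rejoins the route at 22.

Step 17.
- What may go wrong:
  - acid-promoted ionization of the tertiary allylic alcohol while ring A is still electron-rich;
  - Z-to-E isomerization through the arene radical cation;
  - premature ring closure in the oxidizing medium followed by over-oxidation;
  - partial loss of MOM groups.
- Fallback: it sets out from 24, so that the Z alkene never meets tetravalent cerium.
  - (NH4)2Ce(NO3)6 oxidation at the acid-stable alkyne stage gives the alkynylquinone F4.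
  - Hydrogenation over Pd/CaCO3-Pb(OAc)2 in EtOAc without amine additive reduces the quinone to the hydroquinone and the alkyne to the Z alkene, giving the (Z)-alkenylhydroquinone F5.
  - F5 is kept neutral and free of base, so that neither dehydration onto O9a nor early lactonization sets in. It is oxidized directly with Ag2O in Et2O, which rejoins the route at 26.

**Further compounds**
F1 | step 18 | chromenequinone (C7 and C9a carbonyls, pyran fused at C8/C9) | CC(C)=CCC1=C(Oc3c(CC=C(C)C)c(OCOC)cc(OCOC)c3C(=O)Oc3c(F)c(F)c(F)c(F)c3F)C(=O)C2=C(OC(C)(C)C=C2)C1=O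
F2 | step 12 | 3-(3-hydroxy-3-methylbut-1-ynyl)-2,5-dimethoxy-6-(3-methylbut-2-enyl)phenol | CC(C)=CCc1c(O)c(OC)c(C#CC(C)(C)O)cc1OC
F3 | step 12 | 3-bromo-2-[3-(3-hydroxy-3-methylbut-1-ynyl)-2,5-dimethoxy-6-(3-methylbut-2-enyl)phenoxy]-4,6-bis(methoxymethoxy)benzaldehyde | CC(C)=CCc1c(OC)cc(C#CC(C)(C)O)c(OC)c1Oc1c(Br)c(OCOC)cc(OCOC)c1C=O
F4 | step 17 | alkynylquinone pentafluorophenyl ester | CC(C)=CCC1=C(Oc2c(CC=C(C)C)c(OCOC)cc(OCOC)c2C(=O)Oc2c(F)c(F)c(F)c(F)c2F)C(=O)C(C#CC(C)(C)O)=CC1=O
F5 | step 17 | (Z)-alkenylhydroquinone pentafluorophenyl ester | CC(C)=CCc1c(O)cc(/C=C\C(C)(C)O)c(O)c1Oc1c(CC=C(C)C)c(OCOC)cc(OCOC)c1C(=O)Oc1c(F)c(F)c(F)c(F)c1F
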